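**Retrosynthetic overview**

1. Numbering: the decalin half is numbered as a drimane (ring A = C1–C5/C10 with C3=O, C4 gem-dimethyl, C10 methyl; ring B = C5–C10 with C6–OH, C7=O, C8–Me, C9 carrying the C11–C12 link); the right half is numbered as a 1-benzoxepine (O1, C2–C5, C5a, C6–C9, C9a; primed where needed).
2. Target ⇒ triol enone (the carbinols at C3, C6 and C3′ are oxidised together at the end) ⇒ Rubottom oxidation of a ring-B 2-silyloxy-1,3-diene ⇒ ring B closed last through the C7–C8 bond, by an acid-promoted ketenium–olefin cyclisation of a C5-bound siloxyalkyne (C6≡C7–OTIPS) onto the C8=C9 ethylidene alkene.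
3. Enabling feature: in ring B the C7 carbonyl carbon lies 1,5 to C8 across C6–C5–C10–C9, and C9 is fully substituted (it carries quaternary C10 and C11). A ketenium ion at C7 is therefore taken up 6-endo by C8 with the charge on tertiary C9; loss of H8 gives the C8=C9 alkene, and the C6=C7 enol silane that results marks C6 alone for oxidation.
4. Cyclisation precursor ⇒ B-alkyl Suzuki–Miyaura coupling (C9–C11) of a ring-A enol triflate with the 6-vinyl benzoxepine; ring A ⇒ enantioselective Michael addition and aldol closure (Robinson annulation), gem-dimethylation, then hydroboration and alkyne homologation at C5.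
5. Right half ⇒ one bis-epoxide cascade (oxepane first, then the cyclohexane, allylsilane-terminated) of a geranyl-derived S,S,S bis-epoxide; ring order: oxepane, right-hand cyclohexane, ring A, ring B.

Key step: step 22

Remark on the chemistry: C5 (formed in step 14) and C6 (formed in step 23) end as sp2 carbons of the diosphenol. Both are expected as epimer mixtures, are carried as such, and are written without configuration in the SMILES.

**Right half**

Step 1
Reactants: 1 geranyl bromide; 2 methyl acetoacetate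
Product: 3 methyl (6E)-7,11-dimethyl-3-oxododeca-6,10-dienoate
Conditions: 2, NaH, THF, 0 °C; n-BuLi, 0 °C; then 1, 0 °C → rt; aq. NH4Cl
Reagents that add atoms: none
Why: γ-Alkylation of the acetoacetate dianion, whose terminal carbanion is the more reactive one, by SN2 at the primary allylic bromide, which keeps the E geometry.

Step 2
Reactants: 3 methyl (6E)-7,11-dimethyl-3-oxododeca-6,10-dienoate
Product: 4 methyl (2Z,6E)-3-[(diethoxyphosphoryl)oxy]-7,11-dimethyldodeca-2,6,10-trienoate
Conditions: NaH, Et2O, 0 °C; ClP(O)(OEt)2, 0 °C → rt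
Reagents that add atoms: diethyl chlorophosphate, CCOP(Cl)(=O)OCC
Why: O-Phosphorylation of the sodium-chelated enolate of the β-keto ester should give the Z enol phosphate (enolate O-phosphorylation).

Step 3
Reactants: 4 methyl (2Z,6E)-3-[(diethoxyphosphoryl)oxy]-7,11-dimethyldodeca-2,6,10-trienoate
Product: 5 methyl (2Z,6E)-7,11-dimethyl-3-[(trimethylsilyl)methyl]dodeca-2,6,10-trienoate
Conditions: Me3SiCH2MgCl, Ni(acac)2 (5 mol%), THF, 0 °C → rt
Reagents that add atoms: (trimethylsilyl)methylmagnesium chloride, C[Si](C)(C)C[Mg]Cl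
Why: Nickel-catalysed Kumada-type cross-coupling of the enol phosphate proceeds with retention of alkene geometry and installs the allylsilane whose CH2 carbon becomes the secondary methyl carbon of the right half.

Step 4
Reactants: 5 methyl (2Z,6E)-7,11-dimethyl-3-[(trimethylsilyl)methyl]dodeca-2,6,10-trienoate
Product: 6 methyl (2Z)-5-[(2S,3S)-3-{2-[(2S)-3,3-dimethyloxiran-2-yl]ethyl}-3-methyloxiran-2-yl]-3-[(trimethylsilyl)methyl]pent-2-enoate
Conditions: L-fructose-derived Shi ketone (1,2:4,5-di-O-isopropylidene-β-L-erythro-2,3-hexodiulo-2,6-pyranose, 0.4 equiv), KHSO5 (as 2KHSO5·KHSO4·K2SO4), K2CO3, Bu4NHSO4, MeCN/CH2(OMe)2/aq. Na2B4O7, 0 °C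
Reagents that add atoms: potassium peroxymonosulfate, [K+].[O-]S(=O)(=O)OO
Why: Shi asymmetric epoxidation: the chiral dioxirane epoxidises the two electron-rich trisubstituted alkenes through a spiro transition state (the L-configured ketone should give the S,S and S epoxides, the D-fructose-derived one giving the R series), while the ester-conjugated alkene is too electron-poor to react.

Step 5
Reactants: 6 methyl (2Z)-5-[(2S,3S)-3-{2-[(2S)-3,3-dimethyloxiran-2-yl]ethyl}-3-methyloxiran-2-yl]-3-[(trimethylsilyl)methyl]pent-2-enoate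
Product: 8 methyl (3S,5aS,6R,9aS)-3-hydroxy-2,2,5a-trimethyl-7-methylidenedecahydro-1-benzoxepine-6-carboxylate, via trimethylsilyl ether 7 (not isolated)
Conditions: Me3SiOTf (0.3 equiv), 2,6-di-tert-butyl-4-methylpyridine (0.5 equiv), CH2Cl2, −78 °C; then 1 M HCl, THF, 0 °C
Reagents that add atoms: none
Why: Silyl triflate-initiated epoxide-opening cascade (oxacyclisation then carbacyclisation): the silylated terminal epoxide is opened at its tertiary carbon by the oxygen of the internal epoxide to close the oxepane, the epoxonium ion is opened with inversion at its tertiary carbon (C5a) by the allylsilane through a chair transition state (the E-derived epoxide gives the trans ring fusion and the equatorial ester gives 6R), and loss of the silyl group gives the exocyclic methylene and returns Me3SiOTf, while C3 and C9a keep their epoxide configurations.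

Step 6
Reactants: 8 methyl (3S,5aS,6R,9aS)-3-hydroxy-2,2,5a-trimethyl-7-methylidenedecahydro-1-benzoxepine-6-carboxylate
Product: 9 methyl (3S,5aS,6R,7R,9aS)-3-hydroxy-2,2,5a,7-tetramethyldecahydro-1-benzoxepine-6-carboxylate
Conditions: H2 (1 atm), PtO2, EtOAc, rt
Reagents that add atoms: none
Why: Heterogeneous hydrogenation of the exocyclic methylene should deliver hydrogen to the face opposite the axial angular methyl on C5a, which places the new C7 methyl axial and cis to the C6 ester (7R); platinum is chosen to limit double-bond migration.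

Step 7
Reactants: 9 methyl (3S,5aS,6R,7R,9aS)-3-hydroxy-2,2,5a,7-tetramethyldecahydro-1-benzoxepine-6-carboxylate
Product: 10 (3S,5aS,6R,7R,9aS)-3-hydroxy-2,2,5a,7-tetramethyldecahydro-1-benzoxepine-6-carbaldehyde
Conditions: i-Bu2AlH (2.3 equiv), CH2Cl2, −78 °C; aq. KNaC4H4O6
Reagents that add atoms: none
Why: Partial reduction of the hindered methyl ester should stop at the tetrahedral aluminium hemiacetal at −78 °C and release the aldehyde on work-up, the first equivalent of hydride being consumed by the free hydroxyl.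

Step 8
Reactants: 10 (3S,5aS,6R,7R,9aS)-3-hydroxy-2,2,5a,7-tetramethyldecahydro-1-benzoxepine-6-carbaldehyde
Product: 11 (3S,5aS,6R,7R,9aS)-6-ethenyl-2,2,5a,7-tetramethyldecahydro-1-benzoxepin-3-ol
Conditions: Ph3PCH3Br (3 equiv), KN(SiMe3)2 (2.8 equiv), THF, 0 °C; then 10, −78 → 0 °C
Reagents that add atoms: methyltriphenylphosphonium bromide, C[P+](c1ccccc1)(c1ccccc1)c1ccccc1.[Br-]
Why: Wittig methylenation of the aldehyde with the unstabilised ylide at low temperature should be faster than epimerisation at C6 and gives the vinyl group that carries C12 and C11.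

**Ring A fragment**

Step 9
Reactants: 12 methyl 2-methyl-3-oxobutanoate; 13 but-3-en-2-one
Product: 14 methyl (2S)-2-acetyl-2-methyl-5-oxohexanoate
Conditions: [Pd((S)-BINAP)(H2O)2](OTf)2 (5 mol%), THF, −20 °C
Reagents that add atoms: none
Why: Catalytic enantioselective Michael addition: the chiral square-planar palladium enolate of the β-keto ester adds to the enone on its open face and sets the quaternary carbon (the later C10) as S, the ligand antipode being taken should the sense prove opposite.

Step 10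
Reactants: 14 methyl (2S)-2-acetyl-2-methyl-5-oxohexanoate
Product: 15 methyl (1S)-1,2-dimethyl-4-oxocyclohex-2-ene-1-carboxylate
Conditions: pyrrolidine (0.3 equiv), AcOH (0.3 equiv), toluene, 80 °C
Reagents that add atoms: none
Why: Intramolecular aldol condensation (second half of a Robinson annulation): the enamine of the unhindered side-chain methyl ketone attacks the acetyl carbonyl to close ring A and water is lost to the conjugated enone, the quaternary centre staying untouched.

Step 11
Reactants: 15 methyl (1S)-1,2-dimethyl-4-oxocyclohex-2-ene-1-carboxylate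
Product: 16 methyl (1S)-1,3,3-trimethyl-2-methylidene-4-oxocyclohexane-1-carboxylate
Conditions: KOt-Bu (2.3 equiv), MeI (3 equiv), t-BuOH/THF, 0 °C → rt
Reagents that add atoms: iodomethane, CI
Why: Deconjugative α,α-dimethylation: γ-deprotonation gives the extended dienolate, which is methylated twice at its α-carbon (C4) and leaves the exocyclic C5=C6 methylene.

Step 12
Reactants: 16 methyl (1S)-1,3,3-trimethyl-2-methylidene-4-oxocyclohexane-1-carboxylate
Product: 17 methyl (1S,4R)-4-hydroxy-1,3,3-trimethyl-2-methylidenecyclohexane-1-carboxylate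
Conditions: (S)-Me-CBS oxazaborolidine (10 mol%), catecholborane (1.5 equiv), toluene, −78 °C; aq. NaOH
Reagents that add atoms: none
Why: Corey–Bakshi–Shibata reduction under reagent control (large quaternary C4 against small C2 methylene) should give the 4R carbinol (drimane C3), a centre that is oxidised again in step 24, and catecholborane at −78 °C spares the hindered alkene.

Step 13
Reactants: 17 methyl (1S,4R)-4-hydroxy-1,3,3-trimethyl-2-methylidenecyclohexane-1-carboxylate
Product: 18 methyl (1S,4R)-4-(tert-butyldimethylsilyloxy)-1,3,3-trimethyl-2-methylidenecyclohexane-1-carboxylate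
Conditions: t-BuMe2SiOTf (1.3 equiv), 2,6-lutidine, CH2Cl2, 0 °C
Reagents that add atoms: tert-butyldimethylsilyl trifluoromethanesulfonate, CC(C)(C)[Si](C)(C)OS(=O)(=O)C(F)(F)F
Why: Silylation of the hindered secondary alcohol with the silyl triflate masks the C3 oxygen for the organometallic steps that follow.

Step 14
Reactants: 18 methyl (1S,4R)-4-(tert-butyldimethylsilyloxy)-1,3,3-trimethyl-2-methylidenecyclohexane-1-carboxylate
Product: 19 methyl (1S,4R)-4-(tert-butyldimethylsilyloxy)-2-(hydroxymethyl)-1,3,3-trimethylcyclohexane-1-carboxylate (C2 epimers)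
Conditions: BH3·THF (1.5 equiv), THF, 0 °C → rt; then NaOH, H2O2, 0 °C
Reagents that add atoms: hydrogen peroxide, OO
Why: Anti-Markovnikov hydroboration–oxidation puts boron on the terminal methylene carbon (C6) and hydrogen on C5, whose configuration is not controlled and does not matter, and the hindered ester is reduced far more slowly than the alkene is hydroborated.

Step 15
Reactants: 19 methyl (1S,4R)-4-(tert-butyldimethylsilyloxy)-2-(hydroxymethyl)-1,3,3-trimethylcyclohexane-1-carboxylate (C2 epimers)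
Product: 20 methyl (1S,4R)-4-(tert-butyldimethylsilyloxy)-2-formyl-1,3,3-trimethylcyclohexane-1-carboxylate (C2 epimers)
Conditions: Dess–Martin periodinane (1.3 equiv), NaHCO3, CH2Cl2, rt
Reagents that add atoms: none
Why: Dess–Martin oxidation of the primary alcohol gives the aldehyde under neutral conditions that leave the silyl ether intact.

Step 16
Reactants: 20 methyl (1S,4R)-4-(tert-butyldimethylsilyloxy)-2-formyl-1,3,3-trimethylcyclohexane-1-carboxylate (C2 epimers)
Product: 21 methyl (1S,4R)-4-(tert-butyldimethylsilyloxy)-2-ethynyl-1,3,3-trimethylcyclohexane-1-carboxylate (C2 epimers)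
Conditions: dimethyl (1-diazo-2-oxopropyl)phosphonate (1.5 equiv), K2CO3, MeOH, 0 °C → rt
Reagents that add atoms: dimethyl (1-diazo-2-oxopropyl)phosphonate, COP(=O)(OC)C(=[N+]=[N-])C(C)=O
Why: Ohira–Bestmann (Seyferth–Gilbert) homologation turns the aldehyde carbon into C6 of a terminal alkyne and adds C7, and the ester, which has no α-hydrogen, tolerates the carbonate/methanol medium.

Step 17
Reactants: 21 methyl (1S,4R)-4-(tert-butyldimethylsilyloxy)-2-ethynyl-1,3,3-trimethylcyclohexane-1-carboxylate (C2 epimers)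
Product: 22 methyl (1S,4R)-4-(tert-butyldimethylsilyloxy)-1,3,3-trimethyl-2-[(trimethylsilyl)ethynyl]cyclohexane-1-carboxylate (C2 epimers)
Conditions: LiN(i-Pr)2 (1.2 equiv), THF, −78 °C; Me3SiCl (1.5 equiv)
Reagents that add atoms: chlorotrimethylsilane, C[Si](C)(C)Cl
Why: C-Silylation of the lithium acetylide protects the alkyne C–H for the enolate and palladium chemistry, the non-nucleophilic amide base sparing the non-enolisable ester.

Step 18
Reactants: 22 methyl (1S,4R)-4-(tert-butyldimethylsilyloxy)-1,3,3-trimethyl-2-[(trimethylsilyl)ethynyl]cyclohexane-1-carboxylate (C2 epimers)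
Product: 24 1-{(1S,4R)-4-(tert-butyldimethylsilyloxy)-1,3,3-trimethyl-2-[(trimethylsilyl)ethynyl]cyclohexyl}propan-1-one (C2 epimers), via Weinreb amide 23 (not isolated)
Conditions: MeNH(OMe)·HCl (1.5 equiv), i-PrMgCl (3 equiv), THF, −20 → 0 °C; then EtMgBr (3 equiv), 0 °C → rt
Reagents that add atoms: ethylmagnesium bromide, CC[Mg]Br
Why: Aminolysis of the ester by the magnesium amide gives the Weinreb amide, whose chelated tetrahedral adduct with the Grignard reagent prevents over-addition and releases the ethyl ketone (C9, C8 and the C8 methyl) on work-up.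

Step 19
Reactants: 24 1-{(1S,4R)-4-(tert-butyldimethylsilyloxy)-1,3,3-trimethyl-2-[(trimethylsilyl)ethynyl]cyclohexyl}propan-1-one (C2 epimers)
Product: 25 (1Z)-1-{(1S,4R)-4-(tert-butyldimethylsilyloxy)-1,3,3-trimethyl-2-[(trimethylsilyl)ethynyl]cyclohexyl}prop-1-en-1-yl trifluoromethanesulfonate (C2 epimers)
Conditions: KN(SiMe3)2 (1.2 equiv), THF, −78 °C; PhNTf2 (1.3 equiv)
Reagents that add atoms: N-phenylbis(trifluoromethanesulfonimide), O=S(=O)(N(c1ccccc1)S(=O)(=O)C(F)(F)F)C(F)(F)F
Why: The ketone can enolise only towards C8 because C10 is quaternary, so O-triflation of the potassium enolate gives a single regioisomeric enol triflate, whose alkene geometry has no consequence later.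

**Union and endgame**

Step 20
Reactants: 11 (3S,5aS,6R,7R,9aS)-6-ethenyl-2,2,5a,7-tetramethyldecahydro-1-benzoxepin-3-ol; 25 enol triflate
Product: 27 (3S,5aS,6R,7R,9aS)-6-{(3E)-3-[(1S,4R)-4-(tert-butyldimethylsilyloxy)-1,3,3-trimethyl-2-(trimethylsilylethynyl)cyclohexyl]pent-3-en-1-yl}-2,2,5a,7-tetramethyldecahydro-1-benzoxepin-3-ol (cyclohexyl C2 epimers), via B-alkyl-9-BBN borane 26 (not isolated)
Conditions: 11, 9-BBN (2.5 equiv), THF, rt; then 25, Pd(dppf)Cl2 (10 mol%), AsPh3 (10 mol%), Cs2CO3, DMF/THF/H2O, rt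
Reagents that add atoms: none
Why: B-Alkyl Suzuki–Miyaura coupling: anti-Markovnikov hydroboration of the vinyl group puts boron on C11, and zerovalent palladium joins this primary alkyl group to C9 of the enol triflate with retention, which forms the C9–C11 bond and the trisubstituted C8=C9 alkene in one operation.

Step 21
Reactants: 27 coupled alkynylsilane
Product: 30 bis-triisopropylsilyl siloxyalkyne (27 with the benzoxepin-3-ol as its triisopropylsilyl ether and the alkyne terminus as C≡C–OSi(i-Pr)3), via lithium acetylide 28 (not isolated), via lithium ynolate 29 (not isolated)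
Conditions: MeLi (2.3 equiv), THF, 0 °C → rt; LiOOt-Bu (1.5 equiv, from t-BuOOH and LiN(SiMe3)2), −78 → 0 °C; i-Pr3SiOTf (2.5 equiv), −78 °C
Reagents that add atoms: lithium tert-butyl peroxide, CC(C)(C)OO[Li]; triisopropylsilyl trifluoromethanesulfonate, CC(C)[Si](OS(=O)(=O)C(F)(F)F)(C(C)C)C(C)C
Why: Methyllithium cleaves the C–SiMe3 bond to the lithium acetylide (and deprotonates the hydroxyl), electrophilic oxygen transfer from the lithium peroxide gives the ynolate, and the bulky silyl triflate silylates it on oxygen to the isolable siloxyalkyne while also capping the C3′ alkoxide.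

Step 22
Reactants: 30 bis-triisopropylsilyl siloxyalkyne
Product: 31 ring-B-closed silyl dienol ether (drimane-numbered 3R-OTBS-7-OTIPS-6,8-diene; 10S; C5 epimers; C9 linked through C11–C12 to C6 of the 3-O-TIPS benzoxepine)
Conditions: HNTf2 (10 mol%), CH2Cl2, −78 → −20 °C; Et3N quench
Reagents that add atoms: none
Why: HNTf2 protonates the electron-rich siloxyalkyne at C6 to give an O-silyl ketenium ion centred on C7, which is attacked by C8 of the 1,5-disposed trisubstituted C8=C9 alkene so that the C7–C8 bond forms and the charge moves to tertiary C9; loss of H8 then returns the acid and leaves the conjugated C6=C7(OTIPS)–C8=C9 diene. The closest known reaction type is the Brønsted acid-promoted carbocyclisation of 1-siloxy-1,5-enynes (a ketenium–olefin cyclisation, the mild relative of the intramolecular acylation of alkenes). Ring B is closed in the 6-endo mode with respect to the alkene, the C6=C7 enol ether ending endocyclic. No stereocentre is created: C10 is untouched, and C5 is carried as its epimer mixture, both epimers being able to reach the ring-closing geometry (cis- or trans-fused). The step needs C7–C8 (six-ring) over C7–C9 (five-ring) bond formation and proton loss from C8 instead of C11; the first is secured by Markovnikov polarisation (tertiary cation at C9, itself shielded by quaternary C10) and the second by conjugation with the enol ether, any C9=C11 isomer converging later through the enolisable 6,7-dione. The siloxyalkyne is by far the most basic π-system, so the alkene, the silyl ethers and the oxepane should not be protonated at 10 mol% acid and −78 °C.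

Step 23
Reactants: 31 ring-B-closed silyl dienol ether
Product: 33 triol enone (drimane-numbered 3R-hydroxy-6-hydroxy-8-en-7-one with 3′S-hydroxy benzoxepine; 10S; C5 and C6 epimers), via silyloxy epoxide 32 (not isolated)
Conditions: dimethyldioxirane (1.1 equiv, acetone solution), CH2Cl2, −78 → 0 °C; then HF·pyridine, THF, 0 °C → rt
Reagents that add atoms: dimethyldioxirane, CC1(C)OO1
Why: Rubottom oxidation: the dioxirane epoxidises the most electron-rich alkene, the C6=C7 enol silane, and fluoride then opens the silyloxy epoxide to the C6 hydroxy ketone and removes the other three silyl groups, which leaves the acyloin and both remote carbinols free.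

Step 24
Reactants: 33 triol enone
Product: 34 sodwanone B
Conditions: Dess–Martin periodinane (4.5 equiv), NaHCO3, CH2Cl2, rt
Reagents that add atoms: none
Why: Dess–Martin oxidation of the three secondary alcohols gives the C3 ketone, the oxepanone and the 6,7-dione, and the dione enolises towards C5 to the conjugated diosphenol, which erases the C5 and C6 centres.

**Compound list**

1 | geranyl bromide, (2E)-1-bromo-3,7-dimethylocta-2,6-diene | CC(C)=CCC/C(C)=C/CBr | starting material
2 | methyl acetoacetate | CC(=O)CC(=O)OC | starting material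
3 | methyl (6E)-7,11-dimethyl-3-oxododeca-6,10-dienoate | COC(=O)CC(=O)CC/C=C(\C)CCC=C(C)C | intermediate
4 | methyl (2Z,6E)-3-[(diethoxyphosphoryl)oxy]-7,11-dimethyldodeca-2,6,10-trienoate | COC(=O)/C=C(\OP(=O)(OCC)OCC)CC/C=C(\C)CCC=C(C)C | intermediate
5 | methyl (2Z,6E)-7,11-dimethyl-3-[(trimethylsilyl)methyl]dodeca-2,6,10-trienoate | COC(=O)/C=C(\C[Si](C)(C)C)CC/C=C(\C)CCC=C(C)C | intermediate
6 | methyl (2Z)-5-[(2S,3S)-3-{2-[(2S)-3,3-dimethyloxiran-2-yl]ethyl}-3-methyloxiran-2-yl]-3-[(trimethylsilyl)methyl]pent-2-enoate | COC(=O)/C=C(\C[Si](C)(C)C)CC[C@@H]1O[C@@]1(C)CC[C@@H]1OC1(C)C | intermediate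
7 | methyl (3S,5aS,6R,9aS)-2,2,5a-trimethyl-7-methylidene-3-[(trimethylsilyl)oxy]decahydro-1-benzoxepine-6-carboxylate | COC(=O)[C@@H]1C(=C)CC[C@@H]2OC(C)(C)[C@@H](O[Si](C)(C)C)CC[C@]21C | intermediate
8 | methyl (3S,5aS,6R,9aS)-3-hydroxy-2,2,5a-trimethyl-7-methylidenedecahydro-1-benzoxepine-6-carboxylate | COC(=O)[C@@H]1C(=C)CC[C@@H]2OC(C)(C)[C@@H](O)CC[C@]21C | intermediate
9 | methyl (3S,5aS,6R,7R,9aS)-3-hydroxy-2,2,5a,7-tetramethyldecahydro-1-benzoxepine-6-carboxylate | COC(=O)[C@@H]1[C@H](C)CC[C@@H]2OC(C)(C)[C@@H](O)CC[C@]21C | intermediate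
10 | (3S,5aS,6R,7R,9aS)-3-hydroxy-2,2,5a,7-tetramethyldecahydro-1-benzoxepine-6-carbaldehyde | O=C[C@@H]1[C@H](C)CC[C@@H]2OC(C)(C)[C@@H](O)CC[C@]21C | intermediate
11 | (3S,5aS,6R,7R,9aS)-6-ethenyl-2,2,5a,7-tetramethyldecahydro-1-benzoxepin-3-ol | C=C[C@@H]1[C@H](C)CC[C@@H]2OC(C)(C)[C@@H](O)CC[C@]21C | intermediate
12 | methyl 2-methyl-3-oxobutanoate | CC(=O)C(C)C(=O)OC | starting material
13 | but-3-en-2-one (methyl vinyl ketone) | CC(=O)C=C | starting material
14 | methyl (2S)-2-acetyl-2-methyl-5-oxohexanoate | COC(=O)[C@](C)(C(C)=O)CCC(C)=O | intermediate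
15 | methyl (1S)-1,2-dimethyl-4-oxocyclohex-2-ene-1-carboxylate | COC(=O)[C@@]1(C)CCC(=O)C=C1C | intermediate
16 | methyl (1S)-1,3,3-trimethyl-2-methylidene-4-oxocyclohexane-1-carboxylate | COC(=O)[C@@]1(C)CCC(=O)C(C)(C)C1=C | intermediate
17 | methyl (1S,4R)-4-hydroxy-1,3,3-trimethyl-2-methylidenecyclohexane-1-carboxylate | COC(=O)[C@@]1(C)CC[C@@H](O)C(C)(C)C1=C | intermediate
18 | methyl (1S,4R)-4-(tert-butyldimethylsilyloxy)-1,3,3-trimethyl-2-methylidenecyclohexane-1-carboxylate | COC(=O)[C@@]1(C)CC[C@@H](O[Si](C)(C)C(C)(C)C)C(C)(C)C1=C | intermediate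
19 | methyl (1S,4R)-4-(tert-butyldimethylsilyloxy)-2-(hydroxymethyl)-1,3,3-trimethylcyclohexane-1-carboxylate, C2 epimers | COC(=O)[C@@]1(C)CC[C@@H](O[Si](C)(C)C(C)(C)C)C(C)(C)C1CO | intermediate
20 | methyl (1S,4R)-4-(tert-butyldimethylsilyloxy)-2-formyl-1,3,3-trimethylcyclohexane-1-carboxylate, C2 epimers | COC(=O)[C@@]1(C)CC[C@@H](O[Si](C)(C)C(C)(C)C)C(C)(C)C1C=O | intermediate
21 | methyl (1S,4R)-4-(tert-butyldimethylsilyloxy)-2-ethynyl-1,3,3-trimethylcyclohexane-1-carboxylate, C2 epimers | COC(=O)[C@@]1(C)CC[C@@H](O[Si](C)(C)C(C)(C)C)C(C)(C)C1C#C | intermediate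
22 | methyl (1S,4R)-4-(tert-butyldimethylsilyloxy)-1,3,3-trimethyl-2-[(trimethylsilyl)ethynyl]cyclohexane-1-carboxylate, C2 epimers | COC(=O)[C@@]1(C)CC[C@@H](O[Si](C)(C)C(C)(C)C)C(C)(C)C1C#C[Si](C)(C)C | intermediate
23 | (1S,4R)-4-(tert-butyldimethylsilyloxy)-N-methoxy-N,1,3,3-tetramethyl-2-[(trimethylsilyl)ethynyl]cyclohexane-1-carboxamide (Weinreb amide), C2 epimers | CON(C)C(=O)[C@@]1(C)CC[C@@H](O[Si](C)(C)C(C)(C)C)C(C)(C)C1C#C[Si](C)(C)C | intermediate
24 | 1-{(1S,4R)-4-(tert-butyldimethylsilyloxy)-1,3,3-trimethyl-2-[(trimethylsilyl)ethynyl]cyclohexyl}propan-1-one, C2 epimers | CCC(=O)[C@@]1(C)CC[C@@H](O[Si](C)(C)C(C)(C)C)C(C)(C)C1C#C[Si](C)(C)C | intermediate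
25 | (1Z)-1-{(1S,4R)-4-(tert-butyldimethylsilyloxy)-1,3,3-trimethyl-2-[(trimethylsilyl)ethynyl]cyclohexyl}prop-1-en-1-yl trifluoromethanesulfonate, C2 epimers | C/C=C(\OS(=O)(=O)C(F)(F)F)[C@@]1(C)CC[C@@H](O[Si](C)(C)C(C)(C)C)C(C)(C)C1C#C[Si](C)(C)C | intermediate
26 | (3S,5aS,6R,7R,9aS)-6-[2-(9-borabicyclo[3.3.1]nonan-9-yl)ethyl]-2,2,5a,7-tetramethyldecahydro-1-benzoxepin-3-ol | C1CCC2CCCC1B2CC[C@@H]1[C@H](C)CC[C@@H]2OC(C)(C)[C@@H](O)CC[C@]21C | intermediate
27 | (3S,5aS,6R,7R,9aS)-6-{(3E)-3-[(1S,4R)-4-(tert-butyldimethylsilyloxy)-1,3,3-trimethyl-2-(trimethylsilylethynyl)cyclohexyl]pent-3-en-1-yl}-2,2,5a,7-tetramethyldecahydro-1-benzoxepin-3-ol, cyclohexyl C2 epimers | C/C=C(\CC[C@@H]1[C@H](C)CC[C@@H]2OC(C)(C)[C@@H](O)CC[C@]21C)[C@@]1(C)CC[C@@H](O[Si](C)(C)C(C)(C)C)C(C)(C)C1C#C[Si](C)(C)C | intermediate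
28 | dilithium salt of the desilylated alkyne of 27 (lithium acetylide, lithium 3-alkoxide) | C/C=C(\CC[C@@H]1[C@H](C)CC[C@@H]2OC(C)(C)[C@@H](O[Li])CC[C@]21C)[C@@]1(C)CC[C@@H](O[Si](C)(C)C(C)(C)C)C(C)(C)C1C#C[Li] | intermediate
29 | lithium ynolate of 28 (C≡C–OLi, lithium 3-alkoxide) | C/C=C(\CC[C@@H]1[C@H](C)CC[C@@H]2OC(C)(C)[C@@H](O[Li])CC[C@]21C)[C@@]1(C)CC[C@@H](O[Si](C)(C)C(C)(C)C)C(C)(C)C1C#CO[Li] | intermediate
30 | bis-triisopropylsilyl siloxyalkyne: 27 with 3-O-Si(i-Pr)3 on the benzoxepine and C≡C–OSi(i-Pr)3 on the cyclohexane, cyclohexyl C2 epimers | C/C=C(\CC[C@@H]1[C@H](C)CC[C@@H]2OC(C)(C)[C@@H](O[Si](C(C)C)(C(C)C)C(C)C)CC[C@]21C)[C@@]1(C)CC[C@@H](O[Si](C)(C)C(C)(C)C)C(C)(C)C1C#CO[Si](C(C)C)(C(C)C)C(C)C | intermediate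
31 | ring-B-closed silyl dienol ether: drimane-numbered 3R-OTBS, 7-OTIPS, 6,8-diene, 10S, C5 epimers, C9–C11–C12 link to C6 of the 3-O-TIPS benzoxepine | CC1=C(CC[C@@H]2[C@H](C)CC[C@@H]3OC(C)(C)[C@@H](O[Si](C(C)C)(C(C)C)C(C)C)CC[C@]32C)[C@@]2(C)CC[C@@H](O[Si](C)(C)C(C)(C)C)C(C)(C)C2C=C1O[Si](C(C)C)(C(C)C)C(C)C | intermediate
32 | 6,7-epoxide of 31 (7-silyloxy epoxide), C5 and C6 epimers | CC1=C(CC[C@@H]2[C@H](C)CC[C@@H]3OC(C)(C)[C@@H](O[Si](C(C)C)(C(C)C)C(C)C)CC[C@]32C)[C@@]2(C)CC[C@@H](O[Si](C)(C)C(C)(C)C)C(C)(C)C2C2OC21O[Si](C(C)C)(C(C)C)C(C)C | intermediate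
33 | triol enone: drimane-numbered 3R,6-dihydroxy-8-en-7-one with the 3′S-hydroxy benzoxepine, 10S, C5 and C6 epimers | CC1=C(CC[C@@H]2[C@H](C)CC[C@@H]3OC(C)(C)[C@@H](O)CC[C@]32C)[C@@]2(C)CC[C@@H](O)C(C)(C)C2C(O)C1=O | intermediate
34 | sodwanone B | CC1=C(CC[C@@H]2[C@H](C)CC[C@@H]3OC(C)(C)C(=O)CC[C@]32C)[C@@]2(C)CCC(=O)C(C)(C)C2=C(O)C1=O | target

**Totals and risks**

Total step count: 24. Longest linear sequence: 16 steps (steps 9–24, from methyl 2-methyl-3-oxobutanoate).

Steps most likely to fail:

Step 5 (bis-epoxide cascade). The ester-conjugated allylsilane is a weak π-nucleophile, so capture of the epoxonium ion may be too slow and the cascade may stop after the first oxacyclisation or close a tetrahydropyran. The fallback makes the terminator electron-rich before the cascade. It sets out from 6: reduction with i-Bu2AlH at −78 °C should give allylic alcohol F1, and silylation (t-BuMe2SiCl, imidazole) should give silyl ether F2. F2 is submitted to the same Me3SiOTf cascade (K2CO3/MeOH work-up) to give bicyclic silyl ether F3. Hydrogenation over PtO2 should give saturated silyl ether F4, Bu4NF should free diol F5, and selective oxidation of the primary alcohol (TEMPO, PhI(OAc)2) returns to the route at 10.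

Step 22 (key cyclisation). The tertiary C9 cation may suffer a 1,2-shift from quaternary C10 or collapse through the five-membered mode, and protodesilylation of the siloxyalkyne may outrun ring closure. The fallback closes the same C7–C8 bond by a classical intramolecular acylation of the alkene and installs the enol silane afterwards. It sets out from 30: hydration of the siloxyalkyne (wet AcOH/THF, then K2CO3/MeOH) should give carboxylic acid F6. Its acid chloride ((COCl)2) is cyclised with SnCl4 at −78 °C and treated with DBU to give enone F7. Kinetic deprotonation at C6 (LiN(i-Pr)2, Me3SiCl, −78 °C; C7 is then the only ketone in the molecule) should give trimethylsilyl dienol ether F8, which under the conditions of step 23 returns to the route at 33.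

Step 6 (hydrogenation). Facial selectivity at the exocyclic alkene may be poor, and the double bond may migrate into conjugation with the ester. The fallback makes that migration deliberate and sets both centres by one syn addition. It sets out from 8: DBU should isomerise it to conjugated ester F9, and i-Bu2AlH should give allylic alcohol F10. Hydroxyl-assisted hydrogenation with [Ir(cod)(PCy3)(py)]PF6 should add both hydrogens from the face opposite the adjacent angular methyl, which fixes C6 and C7 cis to each other and gives diol F5 again; oxidation with TEMPO and PhI(OAc)2 returns to the route at 10.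

Further compounds
F1 | step 5 | (2Z)-5-[(2S,3S)-3-{2-[(2S)-3,3-dimethyloxiran-2-yl]ethyl}-3-methyloxiran-2-yl]-3-[(trimethylsilyl)methyl]pent-2-en-1-ol | OC/C=C(\C[Si](C)(C)C)CC[C@@H]1O[C@@]1(C)CC[C@@H]1OC1(C)C
F2 | step 5 | tert-butyldimethylsilyl ether of F1 | CC(C)(C)[Si](C)(C)OC/C=C(\C[Si](C)(C)C)CC[C@@H]1O[C@@]1(C)CC[C@@H]1OC1(C)C
F3 | step 5 | (3S,5aS,6R,9aS)-6-[(tert-butyldimethylsilyloxy)methyl]-2,2,5a-trimethyl-7-methylidenedecahydro-1-benzoxepin-3-ol | CC(C)(C)[Si](C)(C)OC[C@@H]1C(=C)CC[C@@H]2OC(C)(C)[C@@H](O)CC[C@]21C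
F4 | step 5 | (3S,5aS,6R,7R,9aS)-6-[(tert-butyldimethylsilyloxy)methyl]-2,2,5a,7-tetramethyldecahydro-1-benzoxepin-3-ol | CC(C)(C)[Si](C)(C)OC[C@@H]1[C@H](C)CC[C@@H]2OC(C)(C)[C@@H](O)CC[C@]21C
F5 | step 5 | (3S,5aS,6R,7R,9aS)-6-(hydroxymethyl)-2,2,5a,7-tetramethyldecahydro-1-benzoxepin-3-ol | OC[C@@H]1[C@H](C)CC[C@@H]2OC(C)(C)[C@@H](O)CC[C@]21C
F6 | step 22 | carboxylic acid from hydration of 30 (C5–CH2–CO2H, both silyl ethers kept), cyclohexyl C2 epimers | C/C=C(\CC[C@@H]1[C@H](C)CC[C@@H]2OC(C)(C)[C@@H](O[Si](C(C)C)(C(C)C)C(C)C)CC[C@]21C)[C@@]1(C)CC[C@@H](O[Si](C)(C)C(C)(C)C)C(C)(C)C1CC(=O)O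
F7 | step 22 | ring-B-closed 8-en-7-one (3R-OTBS, 3′-OTIPS, 10S, C5 epimers) | CC1=C(CC[C@@H]2[C@H](C)CC[C@@H]3OC(C)(C)[C@@H](O[Si](C(C)C)(C(C)C)C(C)C)CC[C@]32C)[C@@]2(C)CC[C@@H](O[Si](C)(C)C(C)(C)C)C(C)(C)C2CC1=O
F8 | step 22 | 7-(trimethylsilyloxy)-6,8-diene analogue of 31 (C5 epimers) | CC1=C(CC[C@@H]2[C@H](C)CC[C@@H]3OC(C)(C)[C@@H](O[Si](C(C)C)(C(C)C)C(C)C)CC[C@]32C)[C@@]2(C)CC[C@@H](O[Si](C)(C)C(C)(C)C)C(C)(C)C2C=C1O[Si](C)(C)C
F9 | step 6 | methyl (3S,5aS,9aS)-3-hydroxy-2,2,5a,7-tetramethyl-2,3,4,5,5a,8,9,9a-octahydro-1-benzoxepine-6-carboxylate | COC(=O)C1=C(C)CC[C@@H]2OC(C)(C)[C@@H](O)CC[C@]21C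
F10 | step 6 | (3S,5aS,9aS)-6-(hydroxymethyl)-2,2,5a,7-tetramethyl-2,3,4,5,5a,8,9,9a-octahydro-1-benzoxepin-3-ol | OCC1=C(C)CC[C@@H]2OC(C)(C)[C@@H](O)CC[C@]21C
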